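**Retrosynthetic overview** (germacrane numbering: C6–O lactone, C8–OH, C14–O methacrylate, C15–OAc)
1. Target ⇒ macrocyclic α‑(diethoxyphosphoryl)lactone. C11=C13 comes from a final HWE reaction with CH2O, and the C14 ester from a selective acylation, so the main line needs no protecting-group steps.
2. Cyclodecadiene (third ring formed) ⇒ RCM at C1=C10 of an open triene. The ten-membered ring favours the ring‑cis alkene.
3. C8–C9 ⇒ catalyst-controlled 2‑(oxymethyl)allylation of a C8 aldehyde. C5–C6 ⇒ NHK addition of a geometrically pure alkenyl iodide (C1–C5 plus C15) to a C6 aldehyde.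
4. trans‑γ‑Lactone plus C8 aldehyde (second ring) ⇒ retro‑aldol/lactonisation of a donor–acceptor cyclopropane, itself obtained by ozonolysis of a 2‑oxabicyclo[3.1.0]hexene.
5. That bicycle (first ring) ⇒ enantioselective dearomative cyclopropanation of methyl 2‑furoate with a diazophosphonoacetate. Furan C3/C4/C5 become C6/C7/C8, the carbene carbon becomes C11 and its ester carbon C12.

Assumption: the SMILES is read literally, i.e. (6R,7R,8R) with both ring alkenes ring‑cis (C2 cis to C9, C3 cis to C6; CIP E,E); step 2 is written for the catalyst antipode that gives this series in a test run; the catalyst antipode named in step 9 is the one expected to give it, and the mirror-image catalyst is used if a test run shows the opposite sense.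

**Step 1**
Reactants: 1 triethyl phosphonoacetate
Product: 2 ethyl 2-diazo-2-(diethoxyphosphoryl)acetate
Conditions: p‑ABSA (1.1 equiv), DBU (1.2 equiv), MeCN, 0 °C to rt
Reagents that add atoms: 4-acetamidobenzenesulfonyl azide (p‑ABSA), CC(=O)Nc1ccc(cc1)S(=O)(=O)N=[N+]=[N-]
Why: Regitz diazo transfer, in which DBU deprotonates the doubly activated CH2, the carbanion attacks the terminal azide nitrogen and the triazene collapses to the diazo compound and the sulfonamide; no stereocentre is involved.

**Step 2 (key step)**
Reactants: 2 ethyl 2-diazo-2-(diethoxyphosphoryl)acetate; 3 methyl furan-2-carboxylate (5 equiv)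
Product: 4 methyl (1R,5S)-6-(diethoxyphosphoryl)-6-(ethoxycarbonyl)-2-oxabicyclo[3.1.0]hex-3-ene-3-carboxylate (either C6 epimer)
Conditions: Rh2(TCPTTL)4 (1 mol %, antipode giving the (1R,5S) adduct), PhCF3, 60 °C, 2 added over 10 h
Reagents that add atoms: none
Why: Proposed new method: dearomative Rh(II)-carbenoid cyclopropanation, in which the strongly electrophilic diacceptor carbenoid is attacked by the unsubstituted, enol-ether-like C4=C5 bond of the furoate (bond to C5 leading), the C2 ester damps donation from the ring oxygen so that the dipolar transition state closes to the cyclopropane instead of unravelling to a dienal or re-aromatising, and the chiral pocket of the phthalimido-carboxylate catalyst selects the furan face and so sets C7 (and the transient C8 centre) absolutely, C11 being irrelevant; the closest known reaction types are the Cu(I)–bis(oxazoline) cyclopropanation of methyl 2-furoate with ethyl diazoacetate and Rh(II)-carboxylate-catalysed enantioselective cyclopropanations with diacceptor diazo compounds.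

**Step 3**
Reactants: 4 bicyclic adduct
Product: 6 ethyl (2R,3R)-1-(diethoxyphosphoryl)-2-formyl-3-[(2-methoxy-2-oxoacetyl)oxy]cyclopropane-1-carboxylate (CHO and oxalyloxy cis), via primary ozonide 5 (not isolated)
Conditions: O3/O2, CH2Cl2, −78 °C; then Me2S, −78 °C to rt
Reagents that add atoms: ozone, [O-][O+]=O
Why: Ozonolysis (Criegee cleavage, reductive work-up) of the only C=C turns furan C3 into the C6 aldehyde and furan C2 into a methyl oxalate that masks the C8 cyclopropanol, and no stereocentre is touched.

**Step 4**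
Reactants: 7 but-3-en-1-ylmagnesium bromide; 8 trimethyl(prop-2-yn-1-yloxy)silane
Product: 12 (E)-2-(iodomethylidene)hex-5-en-1-ol, via butenylcopper 9 (not isolated), via alkenylcopper adduct 10 (not isolated), via silyl ether iodide 11 (not isolated)
Conditions: CuBr·SMe2 (1 equiv), Et2O–THF–Me2S, −45 °C; 8, −25 °C; I2, −78 to 0 °C; 1 M HCl work-up
Reagents that add atoms: iodine, II
Why: Normant syn-carbocupration places butenyl on the internal and Cu on the terminal alkyne carbon from the same face (the bulky, weakly coordinating OTMS group disfavours the reversed, allene-forming orientation), and iodinolysis with retention fixes I cis to the butenyl chain, i.e. the ring‑cis C4=C5 geometry, before the acid work-up removes TMS.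

**Step 5**
Reactants: 12 (E)-2-(iodomethylidene)hex-5-en-1-ol
Product: 13 (E)-2-(iodomethylidene)hex-5-en-1-yl acetate
Conditions: Ac2O, Et3N, DMAP (cat.), CH2Cl2, 0 °C
Reagents that add atoms: acetic anhydride, CC(=O)OC(C)=O
Why: DMAP-catalysed O-acetylation of the only hydroxyl installs the final C15 acetate without touching the alkenyl iodide.

**Step 6**
Reactants: 6 cyclopropanecarbaldehyde; 13 alkenyl iodide (1.5 equiv)
Product: 14 ethyl (2S,3R)-2-[(1R,2E)-3-(acetoxymethyl)-1-hydroxyhepta-2,6-dien-1-yl]-1-(diethoxyphosphoryl)-3-[(2-methoxy-2-oxoacetyl)oxy]cyclopropane-1-carboxylate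
Conditions: CrCl2 (4 equiv), NiCl2 (2 mol %), DMF, rt
Reagents that add atoms: none
Why: Nozaki–Hiyama–Kishi alkenylation adds only to the aldehyde (oxalate, esters, phosphonate and allylic acetate survive) with retention of alkene geometry, and C6 is set by Felkin–Anh attack anti to the cyclopropane C–C(O) bond as in additions to related cyclopropanecarbaldehydes, the minor C6 epimer being removed here by chromatography so that it cannot erode the ee later.

**Step 7**
Reactants: 14 NHK adduct
Product: 17 diethyl {(4S,5R)-5-[(1E)-2-(acetoxymethyl)hexa-1,5-dien-1-yl]-4-formyl-2-oxooxolan-3-yl}phosphonate (C3 epimers), via cyclopropanol 15 (not isolated), via ring-opened hydroxy aldehyde 16 (not isolated)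
Conditions: Et3N (0.5 equiv), MeOH, 0 °C to rt; used directly
Reagents that add atoms: none
Why: The very labile oxalate is methanolysed in preference to the acetate, the freed cyclopropanol undergoes retro-aldol opening of the donor–acceptor cyclopropane (C8–C11 bond) to the C8 aldehyde and a phosphonoacetate carbanion that is protonated, and the C6–OH lactonises on the ethyl ester, keeping the C6/C7 trans relationship (also the thermodynamic one) and leaving C11 as an inconsequential epimer mixture.

**Step 8**
Reactants: 18 2-methylprop-2-en-1-ol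
Product: 21 tributyl{2-[(trimethylsilyloxy)methyl]prop-2-en-1-yl}stannane, via dilithio dianion 19 (not isolated), via stannyl lithium alkoxide 20 (not isolated)
Conditions: n‑BuLi (2.2 equiv), TMEDA, Et2O, 0 °C to rt; Bu3SnCl (1.0 equiv), −78 °C; TMSCl (1.2 equiv), −78 °C to rt
Reagents that add atoms: tributyltin chloride, CCCC[Sn](Cl)(CCCC)CCCC; chlorotrimethylsilane, C[Si](C)(C)Cl
Why: Double lithiation (alkoxide plus allylic CH3) gives a dianion whose carbanion is stannylated first and whose remaining alkoxide is then silylated, and the allyl unit carries two equivalent CH2 termini so no regiochemical question arises later.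

**Step 9**
Reactants: 17 lactone aldehyde; 21 allylstannane (1.5 equiv)
Product: 23 diethyl {(4R,5R)-5-[(1E)-2-(acetoxymethyl)hexa-1,5-dien-1-yl]-4-[(1R)-1-hydroxy-3-(hydroxymethyl)but-3-en-1-yl]-2-oxooxolan-3-yl}phosphonate, via C14 silyl ether 22 (not isolated)
Conditions: (R)‑BINOL (40 mol %), Ti(OiPr)4 (20 mol %), 4 Å MS, CH2Cl2, −20 °C; then 0.5 M citric acid, MeOH, 0 °C
Reagents that add atoms: none
Why: Keck asymmetric allylation, in which the (R)-BINOL–Ti(IV) Lewis acid activates only the aldehyde and steers the 2-substituted allylstannane (SE2') to its Re face, setting 8R (1,3-anti to the C6 oxygen) under catalyst control irrespective of the weak substrate bias, after which the mild acid work-up cleaves the primary TMS ether.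

**Step 10**
Reactants: 23 diol triene
Product: 24 diethyl [(3aR,4R,6E,10E,11aR)-10-(acetoxymethyl)-4-hydroxy-6-(hydroxymethyl)-2-oxo-2,3,3a,4,5,8,9,11a-octahydrocyclodeca[b]furan-3-yl]phosphonate (both ring alkenes ring‑cis)
Conditions: Hoveyda–Grubbs II (15 mol %), 1,4-benzoquinone (30 mol %), toluene (1 mM), 80 °C, Ar sparge
Reagents that add atoms: none
Why: Ring-closing metathesis, in which Ru loads on the monosubstituted C1 vinyl group and closes on the 1,1-disubstituted C10 alkene activated by its allylic OH, the trans-lactone and the ring‑cis C4=C5 unit pre-fold the chain, and reversible metathesis with loss of ethene funnels to the ring‑cis trisubstituted alkene, the lower-energy isomer in a ten-membered ring.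

**Step 11**
Reactants: 24 macrocyclic diol
Product: 25 [(3aR,4R,6E,10E,11aR)-10-(acetoxymethyl)-3-(diethoxyphosphoryl)-4-hydroxy-2-oxo-2,3,3a,4,5,8,9,11a-octahydrocyclodeca[b]furan-6-yl]methyl 2-methylprop-2-enoate
Conditions: methacryloyl chloride (1.05 equiv), 2,4,6-collidine (2 equiv), CH2Cl2, −78 to −30 °C
Reagents that add atoms: methacryloyl chloride, C=C(C)C(=O)Cl
Why: Chemoselective O-acylation, because the primary allylic C14–OH reacts far faster than the hindered secondary C8–OH at low temperature and collidine is too weak a base to touch C11–H.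

**Step 12**
Reactants: 25 phosphono lactone
Product: 26 [(3aR,4R,6E,10E,11aR)-10-(acetoxymethyl)-4-hydroxy-3-methylidene-2-oxo-2,3,3a,4,5,8,9,11a-octahydrocyclodeca[b]furan-6-yl]methyl 2-methylprop-2-enoate (CNP0313792.2)
Conditions: K2CO3 (2 equiv), 37 % aq. HCHO (10 equiv), THF, 0 °C, 30–60 min
Reagents that add atoms: formaldehyde, C=O
Why: Horner–Wadsworth–Emmons olefination, in which carbonate deprotonates only the doubly activated C11–H (acetate, methacrylate and the free C8–OH survive the short cold exposure) and loss of diethyl phosphate erases the C11 centre and gives the exocyclic methylene without touching C6, C7 or C8.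

**Compound list**
1 | triethyl phosphonoacetate | CCOC(=O)CP(=O)(OCC)OCC | starting material
2 | ethyl 2-diazo-2-(diethoxyphosphoryl)acetate | CCOC(=O)C(=[N+]=[N-])P(=O)(OCC)OCC | intermediate
3 | methyl furan-2-carboxylate | COC(=O)c1ccco1 | starting material
4 | methyl (1R,5S)-6-(diethoxyphosphoryl)-6-(ethoxycarbonyl)-2-oxabicyclo[3.1.0]hex-3-ene-3-carboxylate | COC(=O)C1=C[C@@H]2C(C(=O)OCC)(P(=O)(OCC)OCC)[C@@H]2O1 | intermediate
5 | primary ozonide of 4 (1,2,3-trioxolane across C3–C4) | COC(=O)C12OOOC1[C@@H]1C(C(=O)OCC)(P(=O)(OCC)OCC)[C@@H]1O2 | intermediate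
6 | ethyl (2R,3R)-1-(diethoxyphosphoryl)-2-formyl-3-[(2-methoxy-2-oxoacetyl)oxy]cyclopropane-1-carboxylate | O=C[C@@H]1C(C(=O)OCC)(P(=O)(OCC)OCC)[C@@H]1OC(=O)C(=O)OC | intermediate
7 | but-3-en-1-ylmagnesium bromide | C=CCC[Mg]Br | starting material
8 | trimethyl(prop-2-yn-1-yloxy)silane | C#CCO[Si](C)(C)C | starting material
9 | but-3-en-1-ylcopper | C=CCC[Cu] | intermediate
10 | alkenylcopper adduct (Cu cis to butenyl) | C=CCC/C(CO[Si](C)(C)C)=C\[Cu] | intermediate
11 | (E)-[2-(iodomethylidene)hex-5-en-1-yl]oxy(trimethyl)silane | C=CCC/C(CO[Si](C)(C)C)=C\I | intermediate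
12 | (E)-2-(iodomethylidene)hex-5-en-1-ol | C=CCC/C(CO)=C\I | intermediate
13 | (E)-2-(iodomethylidene)hex-5-en-1-yl acetate | C=CCC/C(COC(C)=O)=C\I | intermediate
14 | NHK adduct (6R carbinol on the oxalyloxy cyclopropane) | C=CCC/C(COC(C)=O)=C\[C@@H](O)[C@@H]1C(C(=O)OCC)(P(=O)(OCC)OCC)[C@@H]1OC(=O)C(=O)OC | intermediate
15 | free cyclopropanol from 14 | C=CCC/C(COC(C)=O)=C\[C@@H](O)[C@@H]1C(C(=O)OCC)(P(=O)(OCC)OCC)[C@@H]1O | intermediate
16 | ring-opened γ-hydroxy aldehyde phosphonoacetate | C=CCC/C(COC(C)=O)=C\[C@@H](O)[C@@H](C=O)C(C(=O)OCC)P(=O)(OCC)OCC | intermediate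
17 | diethyl {(4S,5R)-5-[(1E)-2-(acetoxymethyl)hexa-1,5-dien-1-yl]-4-formyl-2-oxooxolan-3-yl}phosphonate | C=CCC/C(COC(C)=O)=C\[C@H]1OC(=O)C(P(=O)(OCC)OCC)[C@@H]1C=O | intermediate
18 | 2-methylprop-2-en-1-ol | C=C(C)CO | starting material
19 | dilithio dianion of 18 | [Li]CC(=C)CO[Li] | intermediate
20 | lithium 2-[(tributylstannyl)methyl]prop-2-en-1-olate | C=C(CO[Li])C[Sn](CCCC)(CCCC)CCCC | intermediate
21 | tributyl{2-[(trimethylsilyloxy)methyl]prop-2-en-1-yl}stannane | C=C(CO[Si](C)(C)C)C[Sn](CCCC)(CCCC)CCCC | intermediate
22 | 8R homoallylic alcohol, C14 TMS ether | C=CCC/C(COC(C)=O)=C\[C@H]1OC(=O)C(P(=O)(OCC)OCC)[C@@H]1[C@H](O)CC(=C)CO[Si](C)(C)C | intermediate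
23 | diol triene (6R,7R,8R) | C=CCC/C(COC(C)=O)=C\[C@H]1OC(=O)C(P(=O)(OCC)OCC)[C@@H]1[C@H](O)CC(=C)CO | intermediate
24 | macrocyclic 8,14-diol phosphono lactone | OC/C1=C/CC/C(COC(C)=O)=C\[C@H]2OC(=O)C(P(=O)(OCC)OCC)[C@@H]2[C@H](O)C1 | intermediate
25 | 14-O-methacryloyl phosphono lactone | C=C(C)C(=O)OC/C1=C/CC/C(COC(C)=O)=C\[C@H]2OC(=O)C(P(=O)(OCC)OCC)[C@@H]2[C@H](O)C1 | intermediate
26 | CNP0313792.2 | C=C(C)C(=O)OC/C1=C/CC/C(COC(C)=O)=C\[C@H]2OC(=O)C(=C)[C@@H]2[C@H](O)C1 | target

**Step count and risks**

Total step count: 12. Longest linear sequence: 9 steps (1 → 2 → 4 → 6 → 14 → 17 → 23 → 24 → 25 → 26). Stereocontrol is set as follows: C7 in step 2, C4=C5 in step 4, C6 in step 6, C8 in step 9 and C1=C10 in step 10.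

Step 2 (diacceptor carbenoid on the furoate) is the first risk. The adduct may unravel or re-aromatise, and the ee is unproven. The fallback sets out from 3 and comes back at 4, making the C–P bond after the dearomatisation rather than during it. Compound 3 is cyclopropanated with ethyl diazoacetate under Cu(OTf)2/(R,R)-iPr-bis(oxazoline)/PhNHNH2 in CH2Cl2 at 0 °C. This established reaction gives a crystalline product whose ee can be raised by recrystallisation, namely 6-ethyl 3-methyl (1R,5R,6R)-2-oxabicyclo[3.1.0]hex-3-ene-3,6-dicarboxylate F1. Deprotonation of the cyclopropane ester C6–H with LDA (THF, −78 °C) and quenching with ClP(OEt)2 gives the C6 diethyl phosphonite F2. This is oxidised in the same flask with H2O2 to 4. The configuration at C6 does not matter.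

Step 10 (RCM to a trisubstituted alkene in a ten-membered carbocycle) is the second risk, because dimerisation or no closure may occur. The fallback sets out from 17 and comes back at 24, closing the ring by C–C addition at C1–C10 instead of by metathesis.
- Compound 17 is bromoallylated with (2-bromoallyl)diisopinocampheylborane (reagent control at C8) to give the 8R 2-bromoallyl carbinol F4.
- The monosubstituted alkene of F4 is cleaved selectively (OsO4 cat., NaIO4, 2,6-lutidine) to the C1 aldehyde F5.
- Intramolecular Nozaki–Hiyama–Kishi reaction (CrCl2, NiCl2 cat., DMF, high dilution) closes the ring to the 1-hydroxy-10(14)-methylidene macrocycle F6.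
- Re2O7-catalysed 1,3-transposition of this allylic alcohol moves the oxygen to C14 and the alkene into the ring. This is the thermodynamic product (primary alcohol, trisubstituted ring‑cis alkene) and gives 24, with the non-allylic C8–OH untouched.

Step 4 (regiochemistry of carbocupration of a propargylic ether) is the third risk, because the reversed orientation leads to an allene. The fallback sets out from 7 and comes back at 12, adding the C15 oxygen afterwards instead of carrying it in the alkyne. The organocopper from 7 and CuBr·SMe2 is added to propyne, for which the orientation is secure. Iodinolysis then gives (Z)-1-iodo-2-methylhexa-1,5-diene F3. SeO2 (cat.)/t‑BuOOH allylic oxidation follows the E rule and attacks the methyl group trans to iodine, giving 12.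

**Further compounds**
F1 | step 2 | 6-ethyl 3-methyl (1R,5R,6R)-2-oxabicyclo[3.1.0]hex-3-ene-3,6-dicarboxylate | COC(=O)C1=C[C@@H]2[C@@H](C(=O)OCC)[C@@H]2O1
F2 | step 2 | methyl (1R,5S)-6-(diethoxyphosphanyl)-6-(ethoxycarbonyl)-2-oxabicyclo[3.1.0]hex-3-ene-3-carboxylate | COC(=O)C1=C[C@@H]2C(C(=O)OCC)(P(OCC)OCC)[C@@H]2O1
F3 | step 4 | (Z)-1-iodo-2-methylhexa-1,5-diene | C=CCC/C(C)=C\I
F4 | step 10 | 8R 2-bromoallyl carbinol of 17 | C=CCC/C(COC(C)=O)=C\[C@H]1OC(=O)C(P(=O)(OCC)OCC)[C@@H]1[C@H](O)CC(Br)=C
F5 | step 10 | C1 aldehyde from F4 | O=CCC/C(COC(C)=O)=C\[C@H]1OC(=O)C(P(=O)(OCC)OCC)[C@@H]1[C@H](O)CC(Br)=C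
F6 | step 10 | 1-hydroxy-10(14)-methylidene macrocycle | OC1CC/C(COC(C)=O)=C\[C@H]2OC(=O)C(P(=O)(OCC)OCC)[C@@H]2[C@H](O)CC1=C
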